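The earlier runs and the new flask were generated by integration for substances that don't exist.

If I wanted yield from a solid reagent, I began with the bench rule: each mole of solid reagent gives at most one mole of product, so while c solid reagent stays below c starting material, the yield stops at c solid reagent over c starting material.

| flask | starting material | solid reagent | free catalyst | remark | time |
|---|---|---|---|---|---|
| zeta | 0.50 M | 0.062 M | 12 mM | run made earlier |  |
| gamma | 0.50 M | 0.23 M | 12 mM | run made earlier |  |
| beta | 0.39 M | 0.35 M | 12 mM | run made earlier |  |
| noon | 0.25 M | 0.120 M | 12 mM |  | 20 min |
| winter | 0.50 M | 0.350 M | 12 mM |  | 5.0 min |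

| run | time / min | product / % | starting material / % |
|---|---|---|---|
| zeta | 0.417 | 1.2 | 95.8 |
| zeta | 0.833 | 4.6 | 93.6 |
| zeta | 1.33 | 7.0 | 90.1 |
| zeta | 1.50 | 9.0 | 89.2 |
| zeta | 2.00 | 11.1 | 85.4 |
| zeta | 2.50 | 12.4 | 85.0 |
| gamma | 0.417 | 0.5 | 95.7 |
| gamma | 0.833 | 3.5 | 93.8 |
| gamma | 1.33 | 8.5 | 90.0 |
| gamma | 1.50 | 9.1 | 88.4 |
| gamma | 2.00 | 12.4 | 85.6 |
| gamma | 2.50 | 17.3 | 81.7 |
| beta | 0.200 | 0.6 | 96.2 |
| beta | 0.417 | 1.7 | 96.5 |
| beta | 0.667 | 3.7 | 93.5 |
| beta | 1.33 | 10.3 | 88.4 |
| beta | 2.50 | 22.6 | 75.6 |

(readings scatter by 0.5 percentage points)

- solid, in amounts per volume of the solution: solid reagent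
- reactions considered so far: starting material + free catalyst -> catalyst intermediate A; coupling partner + catalyst intermediate A -> catalyst intermediate B; catalyst intermediate B -> catalyst intermediate C; catalyst intermediate C -> free catalyst + product; solid reagent <-> coupling partner
- at the start none of the solid reagent is in solution

* which of the two ends with the higher amount of product, in percent of the starting material charged ("neither" if they lie within 2 percentage points) (noon / winter / neither)
* product at the end, in percent of the starting material charged, noon
* product at the end, in percent of the starting material charged, winter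

The rule gave 48.0% for noon and 70.0% for winter, so winter looked better. The zeta run supported the rule: its last reading was 12.4%, and its ratio of charges was 12.4%.

But the rule has no clock. At 2.50 min the gamma run held 0.0865 M of product and the beta run 0.0881 M, despite different charges. Between its last two readings the beta run made 0.0410 M min⁻¹. I called this the supply rate, the moles of product made per litre and minute. Drawn back, that line reached zero product at 0.350 min.

The border was the run-out time: this lag plus c solid reagent over the supply rate. Above a ratio of one, time allowed over run-out time, I trusted the ceiling. Below one, I trusted the clock. I reckoned the run-out time of noon at 3.28 min, a ratio of 6.10, and solid reagent was its limiting reagent, with less charged than starting material. Noon's c starting material was lower than in any run, but that ratio left room, and I kept 48.0%. I reckoned the run-out time of winter at 8.89 min, a ratio of 0.562, so I took the supply rate over the time after the lag and got 38.1%.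

The forecast chose noon, with 47.5% for noon and 36% for winter, saying “solid sets the yield ceiling”. Its winter figure was lower than mine.

The flask gave 48.0% for noon and 38.3% for winter, so noon ended higher, as the forecast said. Winter reached 70.0% at 50.0 min. The supply rate over 5.0 min leaves 41.4% of winter's solid reagent, and the flask held 38.9% of its own charge at 5.00 min.

    starting material + free catalyst → catalyst intermediate A (k = 0.740 M⁻¹ s⁻¹)
    coupling partner + catalyst intermediate A → catalyst intermediate B (k = 7.90 M⁻¹ s⁻¹)
    catalyst intermediate B → catalyst intermediate C (k = 0.330 s⁻¹)
    catalyst intermediate C → free catalyst + product (k = 0.340 s⁻¹)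
    solid reagent ⇌ coupling partner, rate k5*(cs5 - [coupling partner]) while solid is left; crystals form when [coupling partner] > cs5 (solubility = 0.390 M, k = 0.00190 s⁻¹)

Take noon with 0.030 M of solid reagent. Its run-out time is 1.08 min, a ratio of 18.5, so the ceiling applies and gives 12.0%. That flask computed to 12.0%, with 83.2% of the starting material left.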